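The flavonol is cut at two neighbouring bonds of ring A, C8a–O1 and C4a–C4. Because C5, C6, C7 and C8 all carry methoxy groups, the ring A fragment is the symmetric 3,4,5,6-tetramethoxybenzyne, and no regiochemical question arises. In one operation the aryne, released by fluoride from an ortho-silyl aryl triflate, inserts into the C–O bond of (E)-4-methoxycinnamic acid, placing the phenolic oxygen and the cinnamoyl carbon on adjacent ring A carbons to give the 2'-hydroxychalcone. The precursor is 2,3,4,5-tetramethoxy-6-(trimethylsilyl)phenyl triflate, made in three steps from 1,2,3,4-tetramethoxybenzene. Iodine-mediated closure of ring C and C3 hydroxylation finish the route.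

Key step: step 4

Remark: direct alkaline hydrogen peroxide oxidation (Algar–Flynn–Oyamada) of a 2'-hydroxychalcone with a 6'-methoxy group tends to divert to the aurone. Ring C is therefore closed first and the C3 hydroxyl is added to the flavone, which costs one step and removes that ambiguity.

Remark: the target has no stereocentre. The transient intermediates that carry stereocentres (the four-membered alkoxide of the key step, the flavanone and the flavone epoxide) are racemic, and their stereocentres are lost again.

Step 1
Reactants: 1 1,2,3,4-tetramethoxybenzene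
Product: 4 2,3,4,5-tetramethoxyphenol, via aryllithium 2 (not isolated), via lithium arylborate 3 (not isolated)
Conditions: n-BuLi (1.1 equiv), TMEDA, THF, 0 °C; B(OMe)3, −78 °C → rt; AcOH, 30% H2O2, 0 °C → rt
Reagents that add atoms: hydrogen peroxide, OO
Why: Directed ortho-lithiation beside a methoxy group (the two free positions of 1 are equivalent by symmetry) gives aryllithium 2, which is borylated to 3 and oxidised at the carbon–boron bond by peroxide, the standard lithiation–borylation–oxidation route from an arene to a phenol.

Step 2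
Reactants: 4 2,3,4,5-tetramethoxyphenol
Product: 5 2-bromo-3,4,5,6-tetramethoxyphenol
Conditions: NBS (1.0 equiv), CH2Cl2, −78 → 0 °C, dark
Reagents that add atoms: N-bromosuccinimide, O=C1CCC(=O)N1Br
Why: Electrophilic aromatic bromination with NBS can only take place at the single unsubstituted ring carbon of 4, which is ortho to the hydroxyl group and strongly activated.

Step 3
Reactants: 5 2-bromo-3,4,5,6-tetramethoxyphenol
Product: 9 2,3,4,5-tetramethoxy-6-(trimethylsilyl)phenyl trifluoromethanesulfonate, via aryl silyl ether 6 (not isolated), via aryllithium 7 (not isolated), via lithium silylphenolate 8 (not isolated)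
Conditions: HMDS, THF, 65 °C, volatiles removed in vacuo; n-BuLi, THF, −100 °C; Tf2O, −100 °C → rt
Reagents that add atoms: hexamethyldisilazane, C[Si](C)(C)N[Si](C)(C)C; trifluoromethanesulfonic anhydride, O=S(=O)(OS(=O)(=O)C(F)(F)F)C(F)(F)F
Why: Silylation of the phenol with HMDS gives 6, bromine–lithium exchange gives 7, a 1,3 oxygen-to-carbon silyl shift (retro-Brook rearrangement) gives phenolate 8 and Tf2O triflates it in the same flask, the standard preparation of ortho-silylaryl triflates from ortho-bromophenols.

Step 4
Reactants: 9 2,3,4,5-tetramethoxy-6-(trimethylsilyl)phenyl trifluoromethanesulfonate (1.5 equiv); 10 (E)-4-methoxycinnamic acid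
Product: 15 (E)-1-(2-hydroxy-3,4,5,6-tetramethoxyphenyl)-3-(4-methoxyphenyl)prop-2-en-1-one, via cesium 4-methoxycinnamate 11 (not isolated), via 3,4,5,6-tetramethoxybenzyne 12 (not isolated), via cesiated aryl ester 13 (not isolated), via benzoxetene alkoxide 14 (not isolated)
Conditions: CsF (4 equiv), anhydrous THF, 125 °C, sealed tube; aq. NH4Cl work-up
Reagents that add atoms: none
Why: Fluoride attacks silicon in 9 and triflate leaves, releasing aryne 12, while CsF turns acid 10 into carboxylate 11. The carboxylate oxygen adds to one aryne carbon to give the ortho-metalated aryl ester 13, whose carbanion attacks the neighbouring ester carbonyl to form the four-membered alkoxide 14; cleavage of the former ester C–O bond then gives the ortho-acylphenoxide, which is protonated on work-up. The closest known reaction type is the fluoride-induced insertion of arynes into the C–O bond of carboxylic acids, α,β-unsaturated acids included, which gives ortho-hydroxyaryl ketones and is mechanistically related to an anionic ortho-Fries shift. No ring of the target closes and no stereocentre is formed; the E double bond of 10 is carried through unchanged. Regioselectivity is not an issue because the aryne is symmetric, each of its two reactive carbons being flanked by a methoxy group, and carbonyl attack instead of conjugate addition is secured by the short tether of the aryl ester, which brings only the acyl carbon within reach of the carbanion. The step needs an anhydrous medium and high temperature so that acyl transfer outruns protonation of 13 to the simple aryl ester.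

Step 5
Reactants: 15 (E)-1-(2-hydroxy-3,4,5,6-tetramethoxyphenyl)-3-(4-methoxyphenyl)prop-2-en-1-one
Product: 17 5,6,7,8-tetramethoxy-2-(4-methoxyphenyl)-4H-chromen-4-one, via flavanone 16 (not isolated)
Conditions: I2 (10 mol %), DMSO, 130 °C; aq. Na2S2O3 work-up
Reagents that add atoms: none
Why: Iodine-catalysed oxidative cyclisation of a 2'-hydroxychalcone in DMSO: oxa-Michael addition of the phenol closes ring C to flavanone 16, which iodine dehydrogenates with DMSO as the terminal oxidant, so that any 16 already present after step 4 converges on the same flavone.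

Step 6
Reactants: 17 5,6,7,8-tetramethoxy-2-(4-methoxyphenyl)-4H-chromen-4-one
Product: 19 3-hydroxy-5,6,7,8-tetramethoxy-2-(4-methoxyphenyl)-4H-chromen-4-one, via flavone epoxide 18 (not isolated)
Conditions: DMDO (acetone solution), CH2Cl2, 0 °C → rt; then p-TsOH·H2O (cat.), rt
Reagents that add atoms: dimethyldioxirane, CC1(C)OO1
Why: Dioxirane epoxidation of the C2–C3 double bond of the flavone gives 18, whose acid-catalysed opening at C2 (cation stabilised by O1 and the 4-methoxyphenyl group) and loss of the C3 proton give the 3-hydroxyflavone, a known flavone-to-flavonol oxidation that tolerates 5-alkoxy and polymethoxy substitution.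

Compound list
1 | 1,2,3,4-tetramethoxybenzene | COc1ccc(OC)c(OC)c1OC | starting material
2 | (2,3,4,5-tetramethoxyphenyl)lithium | [Li]c1cc(OC)c(OC)c(OC)c1OC | intermediate
3 | lithium trimethoxy(2,3,4,5-tetramethoxyphenyl)borate | [Li+].CO[B-](OC)(OC)c1cc(OC)c(OC)c(OC)c1OC | intermediate
4 | 2,3,4,5-tetramethoxyphenol | COc1cc(O)c(OC)c(OC)c1OC | intermediate
5 | 2-bromo-3,4,5,6-tetramethoxyphenol | COc1c(Br)c(O)c(OC)c(OC)c1OC | intermediate
6 | (2-bromo-3,4,5,6-tetramethoxyphenoxy)trimethylsilane | COc1c(Br)c(O[Si](C)(C)C)c(OC)c(OC)c1OC | intermediate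
7 | [2,3,4,5-tetramethoxy-6-(trimethylsilyloxy)phenyl]lithium | [Li]c1c(O[Si](C)(C)C)c(OC)c(OC)c(OC)c1OC | intermediate
8 | lithium 2,3,4,5-tetramethoxy-6-(trimethylsilyl)phenolate | [Li+].COc1c([Si](C)(C)C)c([O-])c(OC)c(OC)c1OC | intermediate
9 | 2,3,4,5-tetramethoxy-6-(trimethylsilyl)phenyl trifluoromethanesulfonate | COc1c(OC)c(OC)c([Si](C)(C)C)c(OS(=O)(=O)C(F)(F)F)c1OC | intermediate
10 | (E)-4-methoxycinnamic acid, (2E)-3-(4-methoxyphenyl)prop-2-enoic acid | COc1ccc(/C=C/C(=O)O)cc1 | starting material
11 | cesium (E)-4-methoxycinnamate | [Cs+].COc1ccc(/C=C/C(=O)[O-])cc1 | intermediate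
12 | 3,4,5,6-tetramethoxybenzyne | COC1=C(OC)C(OC)=C(OC)C#C1 | intermediate
13 | [2,3,4,5-tetramethoxy-6-((E)-4-methoxycinnamoyloxy)phenyl]cesium | [Cs]c1c(OC)c(OC)c(OC)c(OC)c1OC(=O)/C=C/c1ccc(OC)cc1 | intermediate
14 | cesium 3,4,5,6-tetramethoxy-2-[(E)-2-(4-methoxyphenyl)ethenyl]-2H-benzoxet-2-olate, racemic | [Cs+].COc1ccc(/C=C/C2([O-])Oc3c(OC)c(OC)c(OC)c(OC)c32)cc1 | intermediate
15 | (E)-1-(2-hydroxy-3,4,5,6-tetramethoxyphenyl)-3-(4-methoxyphenyl)prop-2-en-1-one | COc1ccc(/C=C/C(=O)c2c(O)c(OC)c(OC)c(OC)c2OC)cc1 | intermediate
16 | 5,6,7,8-tetramethoxy-2-(4-methoxyphenyl)chroman-4-one, racemic | COc1ccc(C2CC(=O)c3c(OC)c(OC)c(OC)c(OC)c3O2)cc1 | intermediate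
17 | 5,6,7,8-tetramethoxy-2-(4-methoxyphenyl)-4H-chromen-4-one | COc1ccc(-c2cc(=O)c3c(OC)c(OC)c(OC)c(OC)c3o2)cc1 | intermediate
18 | 2,3-epoxy-5,6,7,8-tetramethoxy-2-(4-methoxyphenyl)chroman-4-one, racemic, cis-fused, one enantiomer drawn | COc1ccc([C@@]23O[C@@H]2C(=O)c2c(OC)c(OC)c(OC)c(OC)c2O3)cc1 | intermediate
19 | 3-hydroxy-5,6,7,8-tetramethoxy-2-(4-methoxyphenyl)-4H-chromen-4-one | COc1ccc(-c2oc3c(OC)c(OC)c(OC)c(OC)c3c(=O)c2O)cc1 | target

Total step count: 6
Longest linear sequence: 6 steps (1 → 4 → 5 → 9 → 15 → 17 → 19); acid 10 enters at step 4 as a purchased material.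

Steps most likely to fail

Step 4. The ortho-metalated aryl ester may be protonated before the acyl group migrates, so that the reaction stops at simple O-arylation of the acid. The phenoxide product may also be arylated a second time by the excess aryne. Closure of the product to the flavanone is harmless, since step 5 converges. The fallback sets out from phenol 4 and builds the acyl–aryl bond by classical electrophilic acylation. C-acetylation of 4 at its only free ring position with acetic acid and BF3·OEt2 at about 90 °C should give 1-(2-hydroxy-3,4,5,6-tetramethoxyphenyl)ethan-1-one F1. Claisen–Schmidt condensation of F1 with 4-methoxybenzaldehyde (KOH, EtOH, rt) then returns to the route at chalcone 15. Steps 2 and 3 are not needed in this case.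

Step 2. The brominating agent may oxidise the electron-rich para-methoxyphenol to a quinone with loss of a methyl group instead of substituting the ring. The fallback sets out from phenol 4 and avoids both electrophilic halogenation and halogen–metal exchange by using a carbamate-directed ortho-metalation.
- Addition of 4 to isopropyl isocyanate (Et3N cat., CH2Cl2) gives 2,3,4,5-tetramethoxyphenyl N-isopropylcarbamate F2.
- In one flask, TMSOTf/TMEDA masks the N–H, n-BuLi/TMEDA at −78 °C removes the ring proton between the carbamate and a methoxy group, and TMSCl followed by acidic work-up gives 2,3,4,5-tetramethoxy-6-(trimethylsilyl)phenyl N-isopropylcarbamate F3.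
- Et2NH and DBU in MeCN at 40 °C cleave the carbamate to 2,3,4,5-tetramethoxy-6-(trimethylsilyl)phenol F4, which is triflated in the same flask with PhNTf2, returning to the route at silyl triflate 9.

Step 6. Epoxidation of the electron-poor C2–C3 bond may be slow, which would let the dioxirane attack the electron-rich aryl rings or leave flavone unconverted. The fallback sets out from flavone 17 and replaces electrophilic oxidation by deprotonation and borylation. LiN(i-Pr)2 in THF at −78 °C removes the C3 proton to give 3-lithio-5,6,7,8-tetramethoxy-2-(4-methoxyphenyl)-4H-chromen-4-one F5. B(OMe)3 converts this into lithium trimethoxy[5,6,7,8-tetramethoxy-2-(4-methoxyphenyl)-4-oxo-4H-chromen-3-yl]borate F6. Oxidation of the carbon–boron bond with H2O2/AcOH at 0 °C then returns to the route at target 19.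

Further compounds
F1 | step 4 | 1-(2-hydroxy-3,4,5,6-tetramethoxyphenyl)ethan-1-one | CC(=O)c1c(O)c(OC)c(OC)c(OC)c1OC
F2 | step 2 | 2,3,4,5-tetramethoxyphenyl N-isopropylcarbamate | CC(C)NC(=O)Oc1cc(OC)c(OC)c(OC)c1OC
F3 | step 2 | 2,3,4,5-tetramethoxy-6-(trimethylsilyl)phenyl N-isopropylcarbamate | CC(C)NC(=O)Oc1c([Si](C)(C)C)c(OC)c(OC)c(OC)c1OC
F4 | step 2 | 2,3,4,5-tetramethoxy-6-(trimethylsilyl)phenol | COc1c([Si](C)(C)C)c(O)c(OC)c(OC)c1OC
F5 | step 6 | 3-lithio-5,6,7,8-tetramethoxy-2-(4-methoxyphenyl)-4H-chromen-4-one | [Li]c1c(-c2ccc(OC)cc2)oc2c(OC)c(OC)c(OC)c(OC)c2c1=O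
F6 | step 6 | lithium trimethoxy[5,6,7,8-tetramethoxy-2-(4-methoxyphenyl)-4-oxo-4H-chromen-3-yl]borate | [Li+].CO[B-](OC)(OC)c1c(-c2ccc(OC)cc2)oc2c(OC)c(OC)c(OC)c(OC)c2c1=O
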